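**Slow supply.** Starting material goes slowly. Alder keeps 72.0% at 10.0 min, which gives a life of 35.7 min, longer than the run. Target already stands in alder at 0.833 min, at 2.1%, far earlier than that life. So the reckoning takes the catalyst's fast step as finished and the supply of target as steady.

| setting | birch | elm | cedar | alder | Tuesday's | Wednesday's | Thursday's | Sunday's |
|---|---|---|---|---|---|---|---|---|
| starting material | 0.10 M | 0.10 M | 0.10 M | 0.10 M | 0.10 M (fed, over 6.0 min) | 0.10 M | 0.10 M (in portions, 2, over 6.0 min) | 0.10 M |
| second substrate | 0.20 M | 0.20 M | 0.20 M | 0.10 M | 0.200 M | 0.200 M | 0.200 M | 0.200 M (fed, over 6.0 min) |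
| free catalyst | 57 µM | 28 µM | 43 µM | 57 µM | 57 µM | 57 µM | 57 µM | 57 µM |
| temperature | 75 °C | 86 °C | 75 °C | 86 °C | 80 °C | 80 °C | 80 °C |  |
| remark | run made earlier | run made earlier | run made earlier | run made earlier | all else is in the flask from the start; the feed brings no volume worth counting | everything together at the start | first portion at the start, last at 6.0 min | the addition at 50 °C, then warmed to 80 °C; the feed brings no volume worth counting |
| time |  |  |  |  | 10 min | 10 min | 10 min | 10 min |

- birch (time / min: target / %, over-reaction product / %, starting material / %): 0.833: 0.8, 0.4, 98.4; 2.50: 2.6, 0.3, 96.4; 5.00: 5.7, 0, 94.0; 8.00: 7.5, 1.0, 88.7; 10.0: 11.4, 4.5, 88.5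
- elm (time / min: target / %, over-reaction product / %, starting material / %): 0.833: 0, 0, 97.5; 1.50: 2.1, 0, 98.3; 3.00: 3.0, 0, 95.7; 5.00: 4.2, 0.1, 94.0; 10.0: 7.9, 7.3, 85.7
- cedar (time / min: target / %, over-reaction product / %, starting material / %): 2.00: 0.7, 0.6, 97.5; 4.00: 2.1, 0, 96.3; 6.00: 3.7, 0.9, 95.2; 8.00: 4.6, 0.4, 91.3; 10.0: 7.6, 3.1, 91.0
- alder (time / min: target / %, over-reaction product / %, starting material / %): 0.833: 2.1, 0.9, 97.5; 1.50: 4.7, 0, 95.5; 3.00: 6.7, 0.3, 88.6; 5.00: 9.2, 4.1, 84.8; 10.0: 13.2, 13.9, 72.0

(readings scatter by 1 percentage point)

1. the best flask by share of target in target plus over-reaction product; "all alike" if 1.5 percentage points covers them all (Tuesday's / Wednesday's / Thursday's / Sunday's / all alike)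
2. share of target in target plus over-reaction product at the end, Tuesday's
3. share of target in target plus over-reaction product at the end, Wednesday's
4. share of target in target plus over-reaction product at the end, Thursday's
5. share of target in target plus over-reaction product at the end, Sunday's



**Ageing target.** Between those two rungs, target ages. Suppose target arrives steadily and is lost first-order, and call x its exposure, the loss constant times the time since target began. The share of target (the selectivity) is then (1 − e^−x)/x, and the supply rate cancels. The readings allow this. The ratio of over-reaction product to target at 10.0 min reads 0.395 in birch and 0.408 in cedar, with different catalyst.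

**Reading x.** Pooled, the ratio reads 0.400 at 75 °C and 1.00 at 86 °C. Solving the rule gives x of 0.715 and 1.59. Logarithmic interpolation to 80 °C gives 1.03, hence the ageing constant, the fraction of target lost per minute, 0.103 /min. That makes target's life at 80 °C 9.71 min, shorter than the supply life read from alder at 86 °C.

**My reckoning.** Wednesday's ages target for the whole run: 62.5%. Sunday's, taken as cold until the feed ends, has 4.00 min of heat: 82.0%. In Tuesday's, if making follows [starting material], target begins on average at mid-feed: 71.3%. On the same assumption Thursday's, with the first portion ageing from the start and the last from 6.0 min, gives 68.1%. So Sunday's leads this reckoning.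

**The forecast.** The forecast gives 61%, 51%, 60% and 76% for Tuesday's to Sunday's, lower than this reckoning on Wednesday's and Sunday's, and of Sunday's it says: “This is the best, though the warming profile is uncertain”.

**The result.** Tuesday's gives 69.7%, Wednesday's 64.6%, Thursday's 67.3% and Sunday's 81.6%, so Sunday's stands first.

    starting material + free catalyst ⇌ catalyst intermediate A (K = 120 /M, k = 1240 /M/min, Ea = 61.0 kJ/mol, ΔH = −7.00 kJ/mol)
    catalyst intermediate A → free catalyst + target (k = 53.0 /min, Ea = 85.0 kJ/mol)
    second substrate + free catalyst ⇌ catalyst intermediate B (K = 3.10 /M, k = 1080 /M/min, Ea = 49.0 kJ/mol, ΔH = −48.0 kJ/mol)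
    catalyst intermediate B → free catalyst + second product (k = 427 /min, Ea = 67.0 kJ/mol)
    target → over-reaction product (k = 0.0937 /min, Ea = 93.0 kJ/mol)
    (constants at 80 °C)

Moved alone by one same factor up or down, the settings tried, temperature not among them, shift Wednesday's share at most in this order: time (7.3 points), then starting material (0.12 points), then free catalyst (0.12 points), then second substrate (under 0.05 points). With 0.103 /min, Wednesday's flask read at 2.5 min reckons to 88.2% and gives 89.1%. Read at 40 min, it reckons to 23.9% and gives 23.2%.

(The data were generated by integration for an exercise, and the scatter is random.)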